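The numbers are made up; what happens was integrated by code.

I nearly fell into a pitfall with this flask: I multiplied the enzyme's top rate by the time and took the charge for used up.

substrate 14 mM; enzyme 1.4 µM; time 30 h

    substrate + enzyme → product + enzyme, rate k1*[substrate]^2.5*[enzyme]/(1 + ([substrate]/Kh1)^2.5) (Kh1 = 9.96 mM, k1 = 18000 M⁻²·⁵ s⁻¹)
    crystals ⇌ product, rate k2*(cs2 - [product]) while solid is left; crystals form when [product] > cs2 (cs2 = 0.93 mM, k2 = 0.0505 min⁻¹)

- cedar: doubling the amount of enzyme, all else as stated
- larch: doubling the dissolution coefficient of step 2, all else as stated
- alder: doubling the solubility in step 2, all else as stated

- product is meant together with its crystals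
- solid, in amounts per volume of the solution: crystals
- run time (flask): 30 h

1. amount of product and crystals together at 30 h, in percent of the substrate charged
2. concentration of product in solution at 15 h, in percent of saturation
3. the change that raises the amount of product and crystals together at 30 h, in percent of the substrate charged most ("none" if none brings more than 2 percentage points) (cedar / larch / alder / none)
4. amount of product and crystals together at 30 h, in percent of the substrate charged, after cedar

1. The crystal step moves product between solution and solid, and the yield counts both forms, so I reckoned the yield from the enzyme step.

2. With substrate far above Kh, the law of the enzyme step flattens at a top rate (the usual Vmax) of 0.898 mM h⁻¹. I then took the turnover count, the top rate times the time over the charge, 1.92.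

3. So the count promised twice the charge, yet the law slows as substrate falls, and I did not trust that promise. To clear this up, I integrated the law. The count a conversion costs is the fraction converted plus 0.474 times the difference in (substrate/Kh)^−1.5 between end and start.

4. Leaving a third of the substrate cost 1.86, of which 1.19 was slowdown. By then the rate was 13.1 % of the top rate. My count was larger than that cost, so I expected a yield slightly above 66.7 %.

5. Doubling the enzyme gave a count of 3.84. Leaving 20.0 % cost 3.70, so I expected slightly above 80.0 %.

6. The forecast gave 67.5 %, 110.1 % of saturation at 15 h, cedar as best and 80.6 % after it, holding that “Larch and alder leave the total unchanged”.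

7. The simulation gave 67.5 %, 110 % of saturation at 15.0 h, cedar as best with a gain of 13 percentage points, and 80.6 % after it.

In this flask, a count of 1.92 bought 67.5 %. At 30.0 h, dissolved product was made at 0.982 times the rate at which it was used up, and crystals held 60.6 % of the charge. The neighbour flask read at 5.0 d had a count of 7.70; leaving 12.5 % of the substrate costs 7.03, less than that count, and that neighbour flask stood at 88.3 %.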